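**Design of a synthesis of (4S)-7,8-dihydroxy-4-(4-hydroxy-8-methoxynaphthalen-1-yl)-3,4-dihydronaphthalen-1(2H)-one (21)**

Compound numbers 1–21 are those of the steps and the compound list. The target is 21, the precursor of the key step is 18 and its product is 20. Tetralone atoms are numbered C1–C8a; naphthalene atoms carry a prime.

## The problem

Target 21 is a 4-aryl-1-tetralone with hydroxyl groups on C7 and C8 and a 4-hydroxy-8-methoxynaphthalen-1-yl group on C4. Its only stereocentre is C4 (S), a tertiary, doubly benzylic C–H. No second centre can relay or correct it, so it must be set by a catalyst and must never afterwards become a cation, radical or carbanion. The bond from C4 to naphthalene C1' is crowded by the methoxy group on the peri carbon C8', which slows both its formation and any reaction beside it. In the tetralone benzene ring, C8a (bearing the carbonyl), C8 (oxygen) and C7 (oxygen) are contiguous. Acylative ring closure of a 4,4-diarylbutanoic acid onto a 3,4-dioxygenated benzene would go para to an oxygen and give the 6,7-dioxygenated isomer instead. The molecule has a catechol and a naphthol, both easily oxidised, beside one methyl ether that must stay, so the oxygens must be distinguished and the phenols freed last. Once the tetralone exists, C4–H is also vinylogously acidic through C4a–C8a–C1=O, which excludes strong base late on. The enabling feature is that C4a, C5, C6, C7 and the C7 oxygen map onto C2–C5 and the ring oxygen of a 2-substituted furan, while C8a and C8 with its oxygen are an alkoxyalkyne joined to C4a through C1, C2, C3 and C4. This is a furan and an alkoxy ynone on a four-atom tether.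

## Retrosynthesis

**21 ⇒ 20.** Two O–C bonds are cut: the benzyl ether on the naphthol oxygen and the methyl ether on the C8 oxygen. Compound 20 has the C7 hydroxyl free and C8 as a methyl ether because that is how the ring construction delivers the two catechol oxygens. Both groups can fall in one operation with BCl3. The benzyl ether is cleaved as such, and the C8 methyl ether lies between the C1 carbonyl and the C7 oxygen, where boron chelation directs cleavage. The naphthyl methyl ether has neither feature. The forward step must therefore distinguish two aryl methyl ethers by chelation alone.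

**20 ⇒ 18.** The bonds C4a–C8a and C7–C8 are cut and the C7 oxygen is returned to a bridge between C7 and C4a. The benzene ring becomes a furan plus a methoxyalkyne, and the ketone ring opens as well. The neighbouring cut at C1–C8a (acylation) gives the wrong regiochemistry, and the cut at C4–C4a (arylation) needs a ready-made 1,2,3,4-tetrasubstituted arene. Precursor 18 is simpler by two rings and by the whole arene substitution problem. The forward reaction is an intramolecular furan Diels–Alder reaction to oxanorbornadiene 19, followed by bridge opening to the phenol. The alkyl group on the ynol oxygen is chosen as methyl, which has no β-hydrogen. The retro-ene loss of an alkene that limits ethyl ynol ethers on heating is thereby excluded, and the cycloaddition can be heated as required.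

**18 ⇒ 14 + 15.** The bond between the carbonyl carbon and the alkyne is cut. The acyl donor is the N-methoxy-N-methylamide 14, which stops at the ketone stage. The alkynyl donor is lithium methoxyacetylide 16, made in the flask from 2-chloro-1,1-dimethoxyethane 15. Adding 16 to an aldehyde and oxidising would cost two more steps. The forward step must release the ynone without letting the liberated amines add to it.

**14 ⇒ 12 ⇒ 11.** After the trivial amide formation, the C4–H bond is cut. The stereocentre is traced to hydrogenation of the trisubstituted alkene of the β,γ-unsaturated acid 11, with the carboxylate as the catalyst's handle. Conjugate addition of a naphthyl metal to a furylacrylic acid derivative would give a chain one carbon too short and would need the peri-hindered aryl as nucleophile. The hydrogenation requires 11 as one alkene isomer, because the two isomers would give opposite enantiomers.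

**11 ⇒ 10 ⇒ 3 + 7.** After ester hydrolysis, the bond between naphthalene C1' and the alkene carbon is cut. A Wittig olefination of a naphthyl furyl ketone with a carboxyethyl ylide would reach 11 one step sooner, but as a mixture of alkene isomers with nothing to bias it. Cross-coupling of a stereodefined enol triflate transfers the geometry with retention. The furan is placed on triflate 7 and the naphthalene is the zinc reagent (through 8 and 9 from bromide 3). This makes the route convergent and keeps the triflate's ketone precursor trivial. The coupling must tolerate a peri-substituted arylzinc.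

**7 ⇒ 6 ⇒ 4 + 5.** The triflate C–O bond is cut, then the bond between the acyl carbon and the chain. Keto ester 6 is the Stetter adduct of furfural 4 and methyl acrylate 5. The geometry of 7 comes from the (Z)-enolate that aryl alkyl ketones form.

**3 ⇒ 2 ⇒ 1.** The O–benzyl and C–Br bonds are cut. Bromination must come before benzylation. In 1 the free hydroxyl makes its own ring the more reactive and directs para. Once both oxygens are ethers the two rings and their two para positions can no longer be told apart.

## Roads not taken

**Alternative 1:** The naphthalene, not the tetralone arene, would be made last, by cutting naphthalene C1'–C8a' and C4'–C4a'.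
- Key step: adduct A1 would arise by [4+2] addition of 3-methoxybenzyne A2 (generated in the flask with fluoride) across C2 and C5 of the furan of furyl tetralone A3. A3 already carries the stereocentre and the protected catechol. Acid-mediated bridge opening would then give the 4-substituted 1-naphthol.
- Merits: aryne–furan cycloadditions are fast and dependable. The peri-crowded bond from C4 to the naphthalene is never made by a coupling. The sensitive naphthol appears only at the end.
- Weak points:
  - A1 needs the methoxy carbon of A2 to end beside the bridgehead that carries the bulky tetralone. This is the more congested orientation, and a 2-alkylfuran offers no strong electronic bias toward it, so a mixture leaning the wrong way is expected.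
  - Bridge opening must ionise the bridgehead attached to the stereocentre. A cation beside the doubly benzylic C4–H invites proton loss and erosion of configuration.
  - A3 already contains the C8a/C8/C7 pattern, so the arene problem is moved, not solved.
- Comparison: this road is better at the hindered linkage, which the chosen route must make in step 5 and hydrogenate beside in step 7. Against that, the chosen plan fixes regiochemistry by a tether and by the direction of bridge opening, forms no cation beside C4, and creates the catechol pattern in the key step itself.

**Alternative 2:** The cut is through tetralone C4–C4a and C1–C8a.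
- Key step: cis-cycloadduct A4 would come from a Diels–Alder reaction of the dioxygenated aryne A5 with the acyloxy diene A6. The O-methylmandelate ester of A6, of the handedness that delivers C4 as in the target, is the only source of chirality. The cis relation of C1 and C4 in A4 would carry it to C4 before C1 becomes the ketone and the C2–C3 alkene is reduced.
- Merits: it is the most convergent of the four. Both bonds to the arene form at once from two fragments of similar size, no asymmetric catalyst is needed, and on paper it is shorter than the chosen route.
- Weak points: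
  - Face selection must come from a stereocentre in an ester side chain, several atoms from the diene, in a reaction with an early transition state. Each facial isomer has the opposite configuration at C4.
  - The required orientation rests on the small bias of an alkoxy-substituted aryne toward two diene termini of similar nucleophilicity.
  - A4 is a 1,4-dihydronaphthalene with an acyloxy leaving group at C1 and an acidic hydrogen at C4. Loss of the acid to give a naphthalene, which destroys the stereocentre, is one easy step away.
  - Open-chain dienes also react with arynes by ene and [2+2] paths.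
- Comparison: this road wins on convergence and step count. The chosen plan sets the stereocentre by a catalyst in a separate step whose outcome can be measured and corrected, fixes regiochemistry by a tether, and has no intermediate that aromatises by simple elimination.

**Alternative 3:** The cut is through C2–C3 together with the C4–H bond.
- Key step: protected target A7 would form from α-chloro ketone A8, an aryl chloromethyl ketone with a 1-(naphthyl)vinyl group in the ortho position. Under visible light in an ene-reductase, the reduced flavin cofactor transfers an electron to the C–Cl bond. The α-keto radical adds to the CH2 end of the 1,1-diarylethene (six-membered ring, endo mode). The diaryl-stabilised radical at C4 then takes a hydrogen atom from the flavin semiquinone on one face.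
- Merits: ring closure and stereocentre come in one late, mild step. The alkene is 1,1-disubstituted, so no alkene geometry needs control. This is a real advantage over the chosen route, which spends steps 4 and 5 on a geometrically pure alkene.
- Weak points:
  - Selectivity depends on fitting a substrate with a peri-methoxynaphthyl group and an acetonide into a protein pocket. This cannot be predicted and would need screening and mutagenesis.
  - The established radical precursors for such cyclisations are mainly α-halo amides and esters, so an aryl chloromethyl ketone closing onto a diarylethene stretches the precedent.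
  - Reduction of the C–Cl bond without cyclisation competes.
  - A8 again presupposes an arene with acyl, two oxygens and vinyl on four contiguous carbons, which is the pattern the chosen key step builds.
- Comparison: this road is better on step economy at the stereocentre and needs no geometrically pure alkene. Against that, the chosen plan uses a small-molecule catalyst on a precedented substrate class and solves the arene pattern and the ring closure in one designed step.

Key step: step 10

## Route

Assumptions, each a remark on the chemistry:
- Compounds 1, 4, 5 and 15 are taken as commercial.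
- The ligand configuration written in step 7 is the one expected to lead to (S)-12. The sense of induction must be checked on the first run and the antipodal complex used if it is reversed.
- SIPHOX denotes a 7-(diarylphosphino)-7'-(oxazolin-2-yl)-1,1'-spirobiindane ligand. BArF denotes tetrakis[3,5-bis(trifluoromethyl)phenyl]borate.
- From 12 onward the descriptor stays S, because the furan carbon (later C4a) outranks the naphthyl carbon throughout.

Step 1
Reactants: 1 5-methoxynaphthalen-1-ol
Product: 2 4-bromo-5-methoxynaphthalen-1-ol
Conditions: NBS (1.0 equiv), MeCN, −20 to 0 °C, dark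
Reagents that add atoms: N-bromosuccinimide, O=C1CCC(=O)N1Br
Why: Electrophilic aromatic bromination; the free hydroxyl makes its own ring the more nucleophilic and directs para (C4), the orientation NBS in acetonitrile gives with 1-naphthols and 1-alkoxynaphthalenes, and a peri methoxy group is tolerated at that position as in 1,5-dimethoxynaphthalene.

Step 2
Reactants: 2 4-bromo-5-methoxynaphthalen-1-ol
Product: 3 1-(benzyloxy)-4-bromo-5-methoxynaphthalene
Conditions: BnBr (1.1 equiv), K2CO3 (1.5 equiv), DMF, 25 °C
Reagents that add atoms: benzyl bromide, BrCc1ccccc1
Why: Williamson ether synthesis on a naphthoxide; the benzyl ether withstands the organometallic, basic and hydrogenation steps ahead and is removed at the end by BCl3 without touching a methyl ether.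

Step 3
Reactants: 4 furan-2-carbaldehyde; 5 methyl acrylate
Product: 6 methyl 4-(furan-2-yl)-4-oxobutanoate
Conditions: 3-benzyl-5-(2-hydroxyethyl)-4-methylthiazolium chloride (10 mol %), Et3N (0.3 equiv), dioxane, 80 °C
Reagents that add atoms: none
Why: Stetter reaction; the thiazolylidene turns the aldehyde into an acyl anion equivalent that adds 1,4 to the acrylate, a combination for which furfural is a standard aldehyde.

Step 4
Reactants: 6 methyl 4-(furan-2-yl)-4-oxobutanoate
Product: 7 methyl (3Z)-4-(furan-2-yl)-4-{[(trifluoromethyl)sulfonyl]oxy}but-3-enoate
Conditions: KN(SiMe3)2 (1.05 equiv), THF, −78 °C; PhNTf2 (1.1 equiv), −78 to 0 °C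
Reagents that add atoms: N-phenylbis(trifluoromethanesulfonimide), O=S(=O)(N(c1ccccc1)S(=O)(=O)C(F)(F)F)C(F)(F)F
Why: Kinetic enolisation and O-triflation; the ketone α-CH2 is far more acidic than the ester α-CH2, and aryl alkyl ketones give the (Z)-enolate (oxygen cis to the chain, avoiding A(1,3) strain with the ring), so the triflate should form as the Z isomer, which fixes the alkene geometry for the rest of the route.

Step 5
Reactants: 3 1-(benzyloxy)-4-bromo-5-methoxynaphthalene; 7 methyl (3Z)-4-(furan-2-yl)-4-{[(trifluoromethyl)sulfonyl]oxy}but-3-enoate
Product: 10 methyl (3E)-4-[4-(benzyloxy)-8-methoxynaphthalen-1-yl]-4-(furan-2-yl)but-3-enoate, via aryllithium 8 (not isolated), via arylzinc chloride 9 (not isolated)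
Conditions: 3, n-BuLi (1.05 equiv), THF, −78 °C; ZnCl2 (1.1 equiv), −78 to 0 °C; then 7 (0.9 equiv), Pd2(dba)3 (2.5 mol %), SPhos (10 mol %), THF, 25 to 50 °C
Reagents that add atoms: none
Why: Negishi cross-coupling; bromine–lithium exchange gives 8, zinc chloride gives 9, and zerovalent palladium with the bulky biarylphosphine couples it to the enol triflate with retention, so the naphthyl group takes the triflate's place cis to the CH2CO2Me group (E isomer); the arylzinc tolerates the ester and its acidic C2 protons.

Step 6
Reactants: 10 methyl (3E)-4-[4-(benzyloxy)-8-methoxynaphthalen-1-yl]-4-(furan-2-yl)but-3-enoate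
Product: 11 (3E)-4-[4-(benzyloxy)-8-methoxynaphthalen-1-yl]-4-(furan-2-yl)but-3-enoic acid
Conditions: LiOH·H2O (2 equiv), THF/MeOH/H2O, 0 °C; then 0.5 M HCl to pH 4 at 0 °C
Reagents that add atoms: lithium hydroxide (hydroxide oxygen), [Li+].[OH-]
Why: Ester saponification; at 0 °C hydroxide attacks the ester carbonyl faster than it removes the C2 protons, so the alkene should neither migrate nor lose its geometry, and work-up at pH 4 avoids acid-induced lactonisation onto the electron-rich diarylalkene.

Step 7
Reactants: 11 (3E)-4-[4-(benzyloxy)-8-methoxynaphthalen-1-yl]-4-(furan-2-yl)but-3-enoic acid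
Product: 12 (4S)-4-[4-(benzyloxy)-8-methoxynaphthalen-1-yl]-4-(furan-2-yl)butanoic acid
Conditions: [Ir(cod)((Sa,S)-SIPHOX)]BArF (1 mol %), H2 (6 atm), Et3N (0.5 equiv), MeOH, 25 °C
Reagents that add atoms: none
Why: Carboxylate-directed iridium-catalysed asymmetric hydrogenation of a β,γ-unsaturated acid, established for 4-aryl- and 4,4-diarylbut-3-enoic acids; the carboxylate anchors the substrate on the cationic metal so hydrogen reaches one face of the geometrically defined alkene, and the C4 stereocentre (S) is set by the spiro ligand (catalyst control); furan, arenes and benzyl ether are not reduced by this homogeneous catalyst at 25 °C.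

Step 8
Reactants: 12 (4S)-4-[4-(benzyloxy)-8-methoxynaphthalen-1-yl]-4-(furan-2-yl)butanoic acid
Product: 14 (4S)-4-[4-(benzyloxy)-8-methoxynaphthalen-1-yl]-4-(furan-2-yl)-N-methoxy-N-methylbutanamide, via acylimidazole 13 (not isolated)
Conditions: CDI (1.2 equiv), CH2Cl2, 25 °C; then MeNH(OMe)·HCl (1.5 equiv), 25 °C
Reagents that add atoms: N,O-dimethylhydroxylamine hydrochloride, CNOC.Cl
Why: Amide formation by acyl transfer through acylimidazole 13 under nearly neutral conditions; the stereocentre is γ to the carbonyl and not enolisable, and the furan sees no acid.

Step 9
Reactants: 14 (4S)-4-[4-(benzyloxy)-8-methoxynaphthalen-1-yl]-4-(furan-2-yl)-N-methoxy-N-methylbutanamide; 15 2-chloro-1,1-dimethoxyethane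
Product: 18 (6S)-6-[4-(benzyloxy)-8-methoxynaphthalen-1-yl]-6-(furan-2-yl)-1-methoxyhex-1-yn-3-one, via lithium methoxyacetylide 16 (not isolated), via tetrahedral lithium adduct 17 (not isolated)
Conditions: 15 (2.0 equiv), LiNEt2 (6.0 equiv; from Et2NH, n-BuLi), THF, 0 °C; then 14, −78 °C; AcOH in THF at −78 °C, then pH 7 phosphate buffer
Reagents that add atoms: none
Why: Acylation of an alkynyllithium by an N-methoxy-N-methylamide; three equivalents of amide base per acetal eliminate methanol and HCl and deprotonate the alkyne to give 16 with no strong base left over, chelate 17 holds the tetrahedral stage until the cold quench so a second addition cannot occur, and protonating the amines with acetic acid before the ynone is released should suppress their conjugate addition.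

Step 10
Reactants: 18 (6S)-6-[4-(benzyloxy)-8-methoxynaphthalen-1-yl]-6-(furan-2-yl)-1-methoxyhex-1-yn-3-one
Product: 20 (4S)-4-[4-(benzyloxy)-8-methoxynaphthalen-1-yl]-7-hydroxy-8-methoxy-3,4-dihydronaphthalen-1(2H)-one, via oxanorbornadiene cycloadduct 19 (not isolated)
Conditions: PhMe (0.02 M), BHT (5 mol %), 110 °C, sealed tube, Ar; then PPTS (5 mol %), 25 °C
Reagents that add atoms: none
Why: Proposed new method: an intramolecular furan Diels–Alder reaction whose dienophile is a 1-alkoxy ynone, followed by bridge opening; the closest known reaction type is the thermal intramolecular cycloaddition of 2-alkylfurans with tethered ynones and aromatisation of the 7-oxanorbornadiene to a fused phenol, which has not been shown with an oxygen substituent on the alkyne terminus. The furan adds through C2 and C5 across the triple bond, C2 bonding to the carbonyl-bearing alkyne carbon (tetralone C4a–C8a) and C5 to the methoxy-bearing carbon (C7–C8), to give 19. The ketone ring closes as a six-membered ring over the four-atom tether (type-1 intramolecular [4+2], tether on a diene terminus), and the second six-membered carbocycle, the future benzene ring, is the ring of the cycloadduct itself. The bridge C–O bond at the future C4a then ionises, because that cation is tertiary, allylic and a vinylogous oxocarbenium ion through the enol ether, and loss of the proton from the other bridgehead gives the arene with the former furan oxygen as the C7 hydroxyl; the trace of pyridinium acid completes this if heat alone does not. No stereocentre is created: the two bridgehead centres of 19 vanish on aromatisation and C4 is a spectator under neutral heating. The selectivity needed is regiochemical only and is secured by the tether (which alkyne carbon meets which furan terminus) and by the methoxy group (which bridge bond breaks). The methyl ynol ether has no β-hydrogen, so the retro-ene fragmentation that caps the temperature for ethyl ynol ethers cannot occur, and the polarity is matched because the nucleophilic furan C5 meets the electrophilic β-carbon of the ynone.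

Step 11
Reactants: 20 (4S)-4-[4-(benzyloxy)-8-methoxynaphthalen-1-yl]-7-hydroxy-8-methoxy-3,4-dihydronaphthalen-1(2H)-one
Product: 21 (4S)-7,8-dihydroxy-4-(4-hydroxy-8-methoxynaphthalen-1-yl)-3,4-dihydronaphthalen-1(2H)-one
Conditions: BCl3 (6 equiv), C6HMe5 (5 equiv), CH2Cl2, −78 to 0 °C; MeOH, then aq. NaHCO3
Reagents that add atoms: none
Why: Lewis-acid ether cleavage; BCl3 with pentamethylbenzene as cation scavenger removes the aryl benzyl ether at −78 °C, and on warming the boron held between the C1 carbonyl and the C7 borate cleaves the C8 methyl ether (chelation-assisted demethylation), while the naphthyl methyl ether, with no neighbouring donor, should remain.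

## Compound list

1 | 5-methoxynaphthalen-1-ol | COc1cccc2c(O)cccc12 | starting material
2 | 4-bromo-5-methoxynaphthalen-1-ol | COc1cccc2c(O)ccc(Br)c12 | intermediate
3 | 1-(benzyloxy)-4-bromo-5-methoxynaphthalene | COc1cccc2c(OCc3ccccc3)ccc(Br)c12 | intermediate
4 | furan-2-carbaldehyde (furfural) | O=Cc1ccco1 | starting material
5 | methyl acrylate | C=CC(=O)OC | starting material
6 | methyl 4-(furan-2-yl)-4-oxobutanoate | COC(=O)CCC(=O)c1ccco1 | intermediate
7 | methyl (3Z)-4-(furan-2-yl)-4-{[(trifluoromethyl)sulfonyl]oxy}but-3-enoate | COC(=O)C/C=C(\OS(=O)(=O)C(F)(F)F)c1ccco1 | intermediate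
8 | [4-(benzyloxy)-8-methoxynaphthalen-1-yl]lithium (not isolated) | [Li]c1ccc(OCc2ccccc2)c2cccc(OC)c12 | intermediate
9 | [4-(benzyloxy)-8-methoxynaphthalen-1-yl]zinc chloride (not isolated) | Cl[Zn]c1ccc(OCc2ccccc2)c2cccc(OC)c12 | intermediate
10 | methyl (3E)-4-[4-(benzyloxy)-8-methoxynaphthalen-1-yl]-4-(furan-2-yl)but-3-enoate (naphthyl cis to CH2CO2Me) | COC(=O)C/C=C(/c1ccco1)c1ccc(OCc2ccccc2)c2cccc(OC)c12 | intermediate
11 | (3E)-4-[4-(benzyloxy)-8-methoxynaphthalen-1-yl]-4-(furan-2-yl)but-3-enoic acid | OC(=O)C/C=C(/c1ccco1)c1ccc(OCc2ccccc2)c2cccc(OC)c12 | intermediate
12 | (4S)-4-[4-(benzyloxy)-8-methoxynaphthalen-1-yl]-4-(furan-2-yl)butanoic acid | OC(=O)CC[C@H](c1ccco1)c1ccc(OCc2ccccc2)c2cccc(OC)c12 | intermediate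
13 | 1-{(4S)-4-[4-(benzyloxy)-8-methoxynaphthalen-1-yl]-4-(furan-2-yl)butanoyl}-1H-imidazole (not isolated) | O=C(CC[C@H](c1ccco1)c1ccc(OCc2ccccc2)c2cccc(OC)c12)n1ccnc1 | intermediate
14 | (4S)-4-[4-(benzyloxy)-8-methoxynaphthalen-1-yl]-4-(furan-2-yl)-N-methoxy-N-methylbutanamide | CON(C)C(=O)CC[C@H](c1ccco1)c1ccc(OCc2ccccc2)c2cccc(OC)c12 | intermediate
15 | 2-chloro-1,1-dimethoxyethane | COC(CCl)OC | starting material
16 | lithium methoxyacetylide (not isolated) | [Li]C#COC | intermediate
17 | lithium (6S)-6-[4-(benzyloxy)-8-methoxynaphthalen-1-yl]-6-(furan-2-yl)-1-methoxy-3-[methoxy(methyl)amino]hex-1-yn-3-olate, C3 unassigned (not isolated) | [Li]OC(C#COC)(CC[C@H](c1ccco1)c1ccc(OCc2ccccc2)c2cccc(OC)c12)N(C)OC | intermediate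
18 | (6S)-6-[4-(benzyloxy)-8-methoxynaphthalen-1-yl]-6-(furan-2-yl)-1-methoxyhex-1-yn-3-one | COC#CC(=O)CC[C@H](c1ccco1)c1ccc(OCc2ccccc2)c2cccc(OC)c12 | intermediate
19 | (2S)-2-[4-(benzyloxy)-8-methoxynaphthalen-1-yl]-7-methoxy-11-oxatricyclo[6.2.1.0(1,6)]undeca-6,9-dien-5-one, both bridgehead (C1/C8) diastereomers, bridgeheads unassigned (not isolated) | O=C1CC[C@@H](c2ccc(OCc3ccccc3)c3cccc(OC)c23)C23OC(C=C2)C(OC)=C13 | intermediate
20 | (4S)-4-[4-(benzyloxy)-8-methoxynaphthalen-1-yl]-7-hydroxy-8-methoxy-3,4-dihydronaphthalen-1(2H)-one | O=C1CC[C@@H](c2ccc(OCc3ccccc3)c3cccc(OC)c23)c2ccc(O)c(OC)c21 | intermediate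
21 | (4S)-7,8-dihydroxy-4-(4-hydroxy-8-methoxynaphthalen-1-yl)-3,4-dihydronaphthalen-1(2H)-one | COc1cccc2c(O)ccc([C@@H]3CCC(=O)c4c3ccc(O)c4O)c12 | target

## Step count and least certain steps

Total: 11 steps. Longest linear sequence: 9 steps (1, 2, 5, 6, 7, 8, 9, 10, 11 from compound 1). Steps 3 and 4 form the second branch.

**Step 10 (key step).** The methoxy donor raises the energy of the alkyne acceptor orbital, so ring closure may be too slow. Oligomerisation of the ynol ether or its hydration by adventitious water could then overtake cycloaddition, or bridge opening could stall at 19. The fallback uses only known reaction types, sets out from 14 and returns at 21. Amide 14 is acylated with lithiated 3,3-diethoxyprop-1-yne to give (7S)-7-[4-(benzyloxy)-8-methoxynaphthalen-1-yl]-1,1-diethoxy-7-(furan-2-yl)hept-2-yn-4-one F1. This is a carbon-substituted ynone of the class already known to undergo the thermal intramolecular furan cycloaddition. Heating in toluene and then aqueous acid should give, after bridge opening and acetal hydrolysis, the salicylaldehyde (5S)-5-[4-(benzyloxy)-8-methoxynaphthalen-1-yl]-2-hydroxy-8-oxo-5,6,7,8-tetrahydronaphthalene-1-carbaldehyde F2. Dakin oxidation (H2O2, aq. NaOH, 0 °C, under argon) of the formyl group beside the hydroxyl gives the catechol (4S)-4-[4-(benzyloxy)-8-methoxynaphthalen-1-yl]-7,8-dihydroxy-3,4-dihydronaphthalen-1(2H)-one F3. BCl3 with pentamethylbenzene at −78 °C then removes the benzyl ether to give 21.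

**Step 9.** The liberated secondary amines may add to the push–pull ynone, or the ynol ether may hydrate during work-up. The fallback sets out from 14 and returns at 18. DIBAL-H at −78 °C reduces 14 to (4S)-4-[4-(benzyloxy)-8-methoxynaphthalen-1-yl]-4-(furan-2-yl)butanal F4. Addition of 16 gives (6S)-6-[4-(benzyloxy)-8-methoxynaphthalen-1-yl]-6-(furan-2-yl)-1-methoxyhex-1-yn-3-ol F5 as both carbinol epimers; no Michael acceptor is present while amines are around. Oxidation with MnO2 in CH2Cl2 under neutral conditions gives 18.

**Step 7.** Both substituents on the alkene carbon are aryl and one is very bulky, so face discrimination may be poor, reduction slow, or the double bond may migrate toward the carboxyl group. The fallback sets out from 11 and returns at 12. Hydrogenation with the achiral complex [Ir(cod)(PCy3)(py)]PF6 gives racemic 4-[4-(benzyloxy)-8-methoxynaphthalen-1-yl]-4-(furan-2-yl)butanoic acid F6. This is resolved by crystallising the salt with one enantiomer of 1-phenylethylamine, giving 1-phenylethylammonium (4S)-4-[4-(benzyloxy)-8-methoxynaphthalen-1-yl]-4-(furan-2-yl)butanoate F7; the amine enantiomer used is the one whose salt with the (S)-acid is the less soluble. Acidification to pH 4 returns 12.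

**Step 11.** The naphthyl methyl ether may be lost on prolonged exposure, the chelated ether may be cleaved incompletely, or the freed naphthol may be C-benzylated. The fallback separates the two cleavages; it sets out from 20 and returns at 21. Hydrogenolysis (H2, Pd/C, EtOAc, 25 °C, short contact) removes the benzyl group to give (4S)-7-hydroxy-4-(4-hydroxy-8-methoxynaphthalen-1-yl)-8-methoxy-3,4-dihydronaphthalen-1(2H)-one F8. MgI2·OEt2 in toluene/THF then cleaves only the methyl ether chelated to the carbonyl, giving 21.

**Step 1.** Bromination may occur at C2 or in the methoxy-bearing ring, or the naphthol may be over-oxidised to the quinone. The fallback marks C4 with oxygen instead of bromine; it sets out from 1 and returns at 10.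
- Oxidation of 1 with PhI(OAc)2 in aqueous MeCN gives 5-methoxynaphthalene-1,4-dione F9.
- Reduction with Na2S2O4 gives 5-methoxynaphthalene-1,4-diol F10.
- Benzylation with one equivalent of BnBr and K2CO3 should take the hydroxyl remote from the methoxy group (the peri hydroxyl is hydrogen-bonded and hindered) and give 4-(benzyloxy)-8-methoxynaphthalen-1-ol F11.
- Tf2O and pyridine give 4-(benzyloxy)-8-methoxynaphthalen-1-yl trifluoromethanesulfonate F12.
- Miyaura borylation (B2pin2, PdCl2(dppf), KOAc, dioxane, 80 °C) gives 2-[4-(benzyloxy)-8-methoxynaphthalen-1-yl]-4,4,5,5-tetramethyl-1,3,2-dioxaborolane F13.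
- Suzuki coupling of F13 with 7 (Pd2(dba)3, SPhos, K3PO4, THF/H2O) gives 10.

## Further compounds

F1 | step 10 | (7S)-7-[4-(benzyloxy)-8-methoxynaphthalen-1-yl]-1,1-diethoxy-7-(furan-2-yl)hept-2-yn-4-one | CCOC(OCC)C#CC(=O)CC[C@H](c1ccco1)c1ccc(OCc2ccccc2)c2cccc(OC)c12
F2 | step 10 | (5S)-5-[4-(benzyloxy)-8-methoxynaphthalen-1-yl]-2-hydroxy-8-oxo-5,6,7,8-tetrahydronaphthalene-1-carbaldehyde | O=C1CC[C@@H](c2ccc(OCc3ccccc3)c3cccc(OC)c23)c2ccc(O)c(C=O)c21
F3 | step 10 | (4S)-4-[4-(benzyloxy)-8-methoxynaphthalen-1-yl]-7,8-dihydroxy-3,4-dihydronaphthalen-1(2H)-one | O=C1CC[C@@H](c2ccc(OCc3ccccc3)c3cccc(OC)c23)c2ccc(O)c(O)c21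
F4 | step 9 | (4S)-4-[4-(benzyloxy)-8-methoxynaphthalen-1-yl]-4-(furan-2-yl)butanal | O=CCC[C@H](c1ccco1)c1ccc(OCc2ccccc2)c2cccc(OC)c12
F5 | step 9 | (6S)-6-[4-(benzyloxy)-8-methoxynaphthalen-1-yl]-6-(furan-2-yl)-1-methoxyhex-1-yn-3-ol, both C3 epimers | COC#CC(O)CC[C@H](c1ccco1)c1ccc(OCc2ccccc2)c2cccc(OC)c12
F6 | step 7 | racemic 4-[4-(benzyloxy)-8-methoxynaphthalen-1-yl]-4-(furan-2-yl)butanoic acid | OC(=O)CCC(c1ccco1)c1ccc(OCc2ccccc2)c2cccc(OC)c12
F7 | step 7 | 1-phenylethylammonium (4S)-4-[4-(benzyloxy)-8-methoxynaphthalen-1-yl]-4-(furan-2-yl)butanoate (one amine enantiomer, its configuration not encoded in the SMILES) | CC([NH3+])c1ccccc1.[O-]C(=O)CC[C@H](c1ccco1)c1ccc(OCc2ccccc2)c2cccc(OC)c12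
F8 | step 11 | (4S)-7-hydroxy-4-(4-hydroxy-8-methoxynaphthalen-1-yl)-8-methoxy-3,4-dihydronaphthalen-1(2H)-one | COc1cccc2c(O)ccc([C@@H]3CCC(=O)c4c3ccc(O)c4OC)c12
F9 | step 1 | 5-methoxynaphthalene-1,4-dione | COc1cccc2C(=O)C=CC(=O)c12
F10 | step 1 | 5-methoxynaphthalene-1,4-diol | COc1cccc2c(O)ccc(O)c12
F11 | step 1 | 4-(benzyloxy)-8-methoxynaphthalen-1-ol | COc1cccc2c(OCc3ccccc3)ccc(O)c12
F12 | step 1 | 4-(benzyloxy)-8-methoxynaphthalen-1-yl trifluoromethanesulfonate | COc1cccc2c(OCc3ccccc3)ccc(OS(=O)(=O)C(F)(F)F)c12
F13 | step 1 | 2-[4-(benzyloxy)-8-methoxynaphthalen-1-yl]-4,4,5,5-tetramethyl-1,3,2-dioxaborolane | COc1cccc2c(OCc3ccccc3)ccc(B3OC(C)(C)C(C)(C)O3)c12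
A1 | alternative 1 | 1,4-epoxy-1,4-dihydronaphthalene adduct on the acetonide-protected tetralone, both bridgehead epimers (bridgeheads unassigned), C4 as in the target | COc1cccc2C3C=CC(O3)(c12)[C@@H]1CCC(=O)c4c1ccc1OC(C)(C)Oc14
A2 | alternative 1 | 3-methoxybenzyne | COC1=CC=CC#C1
A3 | alternative 1 | 4-(furan-2-yl)-7,8-(isopropylidenedioxy)-3,4-dihydronaphthalen-1(2H)-one, C4 as in the target | O=C1CC[C@@H](c2ccco2)c2ccc3OC(C)(C)Oc3c21
A4 | alternative 2 | cis-1-(O-methylmandeloyloxy)-4-[4-(benzyloxy)-8-methoxynaphthalen-1-yl]-7,8-(methylenedioxy)-1,4-dihydronaphthalene, C4 as in the target (mandelate configuration not encoded in the SMILES of A4 or A6) | COC(c1ccccc1)C(=O)O[C@H]1C=C[C@@H](c2ccc(OCc3ccccc3)c3cccc(OC)c23)c2ccc3OCOc3c21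
A5 | alternative 2 | 3,4-(methylenedioxy)benzyne | C1OC2=C(O1)C#CC=C2
A6 | alternative 2 | (1E,3E)-4-[4-(benzyloxy)-8-methoxynaphthalen-1-yl]buta-1,3-dien-1-yl O-methylmandelate | COC(c1ccccc1)C(=O)O/C=C/C=C/c1ccc(OCc2ccccc2)c2cccc(OC)c12
A7 | alternative 3 | acetonide- and methoxymethyl-protected target, C4 as in the target | O=C1CC[C@@H](c2ccc(OCOC)c3cccc(OC)c23)c2ccc3OC(C)(C)Oc3c21
A8 | alternative 3 | 2-chloro-1-{2,2-dimethyl-5-[1-(8-methoxy-4-(methoxymethoxy)naphthalen-1-yl)vinyl]-1,3-benzodioxol-4-yl}ethanone | ClCC(=O)c1c(C(=C)c2ccc(OCOC)c3cccc(OC)c23)ccc2OC(C)(C)Oc12
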